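## Retrosynthetic overview

- **Structural basis.** Ring C and its two flanking atoms are kojic acid. O1, C2, C3–O, C4=O, C4a and C8a are the pyranone ring with its 5-OH, and C8–O is the hydroxymethyl arm. Only C5, C6 and C7 of ring A are absent.
- **Last disconnection (ring A).** Cutting C7–C8 and C4a–C5 releases a malonyl three-carbon unit (methyl malonyl chloride) and a 2-(methoxymethyl)-4-pyranone that already carries ring B and both prenyl ethers.
- **C2–C1'.** This bond comes from Suzuki–Miyaura coupling of a 6-bromopyranone with 4-(prenyloxy)phenyl pinacol boronate.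
- **Groups placed on kojic acid, in order.** CH2OH → CH2Cl → CH2OMe, then C6–H → C6–Br, then O–H → O-prenyl.
- **Ring order.** Ring C is bought, ring B is bought and coupled on, and ring A is annulated last. O5 and O7 first appear as free phenols in the final step.

Key step: step 7

Remark on the chemistry: flavone numbering is used for the atoms of every pyranone intermediate (pyranone C2 = C8a, C3 = C4a, side-chain CH2 = C8, C5 = C3, C6 = C2). Prenyl means 3-methylbut-2-en-1-yl. The target has no stereocentre. The acylated intermediate of the key step is racemic at C8, and this centre is lost on aromatisation.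

## Route

Step 1
Reactants: 1 kojic acid, 5-hydroxy-2-(hydroxymethyl)-4H-pyran-4-one
Product: 2 chlorokojic acid, 2-(chloromethyl)-5-hydroxy-4H-pyran-4-one
Conditions: SOCl2 (neat), 20 °C
Reagents that add atoms: thionyl chloride, O=S(Cl)Cl
Why: Chlorodehydroxylation through the chlorosulfite replaces only the activated primary alcohol, while the enolic 5-OH cannot be substituted and comes back unchanged.

Step 2
Reactants: 2 chlorokojic acid
Product: 3 5-hydroxy-2-(methoxymethyl)-4H-pyran-4-one
Conditions: NaOMe (3 equiv), MeOH (dilute), reflux; then 1 M HCl to pH 3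
Reagents that add atoms: sodium methoxide, [Na+].[O-]C
Why: In this Williamson-type SN2 displacement at the allylic-like primary chloride, the first equivalent of base ionises the 5-OH, which shields the ring from methoxide addition, and the large excess of methoxide at high dilution outruns alkylation by the pyranone oxide.

Step 3
Reactants: 3 5-hydroxy-2-(methoxymethyl)-4H-pyran-4-one
Product: 4 2-bromo-3-hydroxy-6-(methoxymethyl)-4H-pyran-4-one
Conditions: NBS (1.05 equiv), MeCN, 0 → 20 °C, dark
Reagents that add atoms: N-bromosuccinimide, O=C1CCC(=O)N1Br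
Why: Electrophilic bromination of the enolic hydroxypyranone goes to the one free position ortho to the hydroxyl (the future C2), as it does with kojic acid itself, and no alkene is yet present to compete for bromine.

Step 4
Reactants: 4 2-bromo-3-hydroxy-6-(methoxymethyl)-4H-pyran-4-one; 5 prenyl bromide
Product: 6 2-bromo-6-(methoxymethyl)-3-(prenyloxy)-4H-pyran-4-one
Conditions: 5 (1.2 equiv), K2CO3, DMF, 20 °C
Reagents that add atoms: prenyl bromide 5, CC(C)=CCBr
Why: Williamson etherification of the acidic enol OH proceeds by SN2 at the primary allylic carbon, and C-alkylation is excluded because the ortho carbon carries bromine.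

Step 5
Reactants: 7 4-(4,4,5,5-tetramethyl-1,3,2-dioxaborolan-2-yl)phenol; 5 prenyl bromide
Product: 8 4,4,5,5-tetramethyl-2-[4-(prenyloxy)phenyl]-1,3,2-dioxaborolane
Conditions: 5 (1.2 equiv), K2CO3, acetone, reflux
Reagents that add atoms: prenyl bromide 5, CC(C)=CCBr
Why: Williamson etherification of the phenol should be clean because the pinacol boronate is inert to carbonate in acetone and leaves the product easy to purify.

Step 6
Reactants: 6 2-bromo-6-(methoxymethyl)-3-(prenyloxy)-4H-pyran-4-one; 8 4,4,5,5-tetramethyl-2-[4-(prenyloxy)phenyl]-1,3,2-dioxaborolane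
Product: 9 2-(methoxymethyl)-5-(prenyloxy)-6-[4-(prenyloxy)phenyl]-4H-pyran-4-one
Conditions: Pd(dppf)Cl2 (5 mol %), K3PO4, 1,4-dioxane/H2O, 70 °C
Reagents that add atoms: none
Why: In this Suzuki–Miyaura coupling the C–Br bond is a vinylogous acyl bromide that adds to zerovalent palladium much faster than the trisubstituted prenyl ethers can ionise, so C2–C1' should form under mild phosphate activation with both ethers intact.

Step 7
Reactants: 9 2-(methoxymethyl)-5-(prenyloxy)-6-[4-(prenyloxy)phenyl]-4H-pyran-4-one; 10 methyl malonyl chloride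
Product: 14 5,7-dihydroxy-8-methoxy-3-(prenyloxy)-2-[4-(prenyloxy)phenyl]-4H-chromen-4-one (target), via lithium dienolate 11 (not isolated), via methoxycarbonylketene 12 (not isolated), via C8-acylated keto ester 13 (not isolated)
Conditions: LiN(SiMe3)2 (2.5 equiv), THF, −78 °C; 10 (1.2 equiv), slow addition, −78 → 0 °C; MeOH (5 equiv), 0 → 45 °C; AcOH, 0 °C
Reagents that add atoms: methyl malonyl chloride 10, COC(=O)CC(Cl)=O
Why: Proposed new method: LiN(SiMe3)2 takes a C8 proton from 9 to give the 2-alkylidene-2H-pyran-4-olate 11 (charge shared by C8, C4a and O4), while the second equivalent of amide converts the far more acidic 10 by E1cB loss of chloride into ketene 12; 11 adds to 12 through its exocyclic γ-carbon, the site where metalated 2-alkyl-4-pyranones accept carbon electrophiles because only this restores the pyranone, so C7–C8 forms and 13 arises directly as its C6 enolate without draining dienolate by proton transfer. In that enolate the ester belongs to the anion and is inert, so methanol is added to turn surplus amide into LiOMe and to shuttle the proton between C6 and the comparably acidic C8, which is flanked by the C7 ketone, the pyranone and the methoxy group. The C8-deprotonated tautomer holding C7 syn to C4a across C8=C8a then attacks the now free ester carbonyl through C4a in a 6-(enolexo)-exo-trig Dieckmann closure of ring A (C4a–C5), methoxide leaves, and loss of the C4a and C6 protons aromatises the ring to the chelated 5-olate, which makes the sequence irreversible. The closest known reactions are side-chain acylation of metalated 2-alkyl-4-pyranones, base-induced cyclisation of β-triketo esters to acylated phloroglucinols, and the formal [3+3] cyclisation of 1,3-bis(silyl enol ethers) with 1,3-dielectrophiles, whereas their union on a pyranone in one flask is new. The step needs carbon over oxygen acylation, C8 before C4a, and a single ring size: an O4-acyl product is itself an acyl donor and feeds back to C8, C4a is reached only intramolecularly, and attack of C6 on C4 or of O4 on C5 is barred because C8 and C4 stand trans across the ring bond C8a=C4a. No stereocentre remains because C8 of racemic 13 becomes sp2, and the 8-methoxy group is fixed by the starting ether, so no 6-methoxy isomer can arise while ring C stays closed.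

## Compound list

1 | kojic acid | O=c1cc(CO)occ1O | starting material
2 | 2-(chloromethyl)-5-hydroxy-4H-pyran-4-one | O=c1cc(CCl)occ1O | intermediate
3 | 5-hydroxy-2-(methoxymethyl)-4H-pyran-4-one | COCc1cc(=O)c(O)co1 | intermediate
4 | 2-bromo-3-hydroxy-6-(methoxymethyl)-4H-pyran-4-one | COCc1cc(=O)c(O)c(Br)o1 | intermediate
5 | prenyl bromide | CC(C)=CCBr | starting material
6 | 2-bromo-6-(methoxymethyl)-3-(prenyloxy)-4H-pyran-4-one | COCc1cc(=O)c(OCC=C(C)C)c(Br)o1 | intermediate
7 | 4-(4,4,5,5-tetramethyl-1,3,2-dioxaborolan-2-yl)phenol | CC1(C)OB(OC1(C)C)c1ccc(O)cc1 | starting material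
8 | 4,4,5,5-tetramethyl-2-[4-(prenyloxy)phenyl]-1,3,2-dioxaborolane | CC(C)=CCOc1ccc(cc1)B1OC(C)(C)C(C)(C)O1 | intermediate
9 | 2-(methoxymethyl)-5-(prenyloxy)-6-[4-(prenyloxy)phenyl]-4H-pyran-4-one | COCc1cc(=O)c(OCC=C(C)C)c(-c2ccc(OCC=C(C)C)cc2)o1 | intermediate
10 | methyl malonyl chloride | COC(=O)CC(Cl)=O | starting material
11 | lithium 2-(methoxymethylidene)-5-(prenyloxy)-6-[4-(prenyloxy)phenyl]-2H-pyran-4-olate (C8=C8a geometry mobile) | [Li+].[O-]C1=CC(=COC)OC(c2ccc(OCC=C(C)C)cc2)=C1OCC=C(C)C | intermediate
12 | methoxycarbonylketene (methyl 3-oxoprop-2-enoate) | COC(=O)C=C=O | intermediate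
13 | methyl 4-methoxy-3-oxo-4-{4-oxo-5-(prenyloxy)-6-[4-(prenyloxy)phenyl]-4H-pyran-2-yl}butanoate (racemic, present as its lithium enolate) | COC(=O)CC(=O)C(OC)c1cc(=O)c(OCC=C(C)C)c(-c2ccc(OCC=C(C)C)cc2)o1 | intermediate
14 | 5,7-dihydroxy-8-methoxy-3,4'-diprenyloxyflavone | COc1c(O)cc(O)c2c(=O)c(OCC=C(C)C)c(-c3ccc(OCC=C(C)C)cc3)oc12 | target

## Step count

Total step count: 7.
Longest linear sequence: 6 (steps 1, 2, 3, 4, 6, 7).

## Steps most likely to fail

**Step 7.**
- What may go wrong:
  - The ketene may be consumed by the amide base or by self-condensation before the dienolate captures it.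
  - The sequence may stall at the unreactive C6 enolate.
  - Methoxide may open ring C, so that reclosure through O5 scrambles the position of the methoxy group (Wessely–Moser-type isomerisation).
- Fallback: this gives up the pyranone annulation and builds ring C last on a preformed ring A by classical flavonol chemistry. It sets out from 5 and comes back to the route at 14.
  - Purchased 2-methoxybenzene-1,3,5-triol is C-acetylated (Ac2O, BF3·OEt2, Friedel–Crafts acylation) to 1-(2,4,6-trihydroxy-3-methoxyphenyl)ethanone F1.
  - Allyl bromide (2 equiv), K2CO3 and acetone should give 1-[4,6-bis(allyloxy)-2-hydroxy-3-methoxyphenyl]ethanone F2. The hydroxyl wedged between acetyl and methoxy stays chelated and is the last to react.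
  - In parallel, 5 and 4-hydroxybenzaldehyde (K2CO3, DMF) give 4-(prenyloxy)benzaldehyde F3.
  - Claisen–Schmidt condensation of the ketone and the aldehyde (KOH, EtOH) gives (E)-1-[4,6-bis(allyloxy)-2-hydroxy-3-methoxyphenyl]-3-[4-(prenyloxy)phenyl]prop-2-en-1-one F4.
  - Algar–Flynn–Oyamada oxidation (H2O2, NaOH, MeOH, 0 °C), which leaves the isolated alkenes alone, closes ring C to 5,7-bis(allyloxy)-3-hydroxy-8-methoxy-2-[4-(prenyloxy)phenyl]-4H-chromen-4-one F5.
  - Etherification with 5 (K2CO3, DMF) gives 5,7-bis(allyloxy)-8-methoxy-3-(prenyloxy)-2-[4-(prenyloxy)phenyl]-4H-chromen-4-one F6.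
  - Tsuji–Trost deallylation (Pd(PPh3)4, morpholine, THF, 20 °C) removes the two unsubstituted allyl groups, which ionise much faster than prenyl ethers, and delivers 14.

**Step 6.**
- What may go wrong:
  - Zerovalent palladium may ionise the O3 prenyl ether, with loss or transfer of the prenyl group.
  - Aqueous base may displace the bromide.
  - The boronate may undergo protodeboronation.
- Fallback: the order is reversed so that no prenyl ether ever meets palladium. It sets out from 4 and comes back to the route at 9.
  - Compound 4 is coupled unprotected with 7 (Pd(OAc)2, SPhos, K3PO4 in excess, 1,4-dioxane/H2O, 80 °C), in the way free halophenols are coupled, to give 3-hydroxy-2-(4-hydroxyphenyl)-6-(methoxymethyl)-4H-pyran-4-one F7.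
  - Both hydroxyl groups are then prenylated in one operation with 5 (2.4 equiv, K2CO3, DMF, 20 °C) to give 9. Steps 4 and 5 fall away.

**Step 2.**
- What may go wrong:
  - The pyranone oxide of one molecule may alkylate the chloromethyl group of another, building oligomers.
  - Methoxide may add to the ring.
- Fallback: the nucleophilic enol oxygen is masked and the alcohol is methylated instead of the chloride being displaced. It sets out from 1 and comes back to the route at 3.
  - Benzyl chloride, NaOH and MeOH/H2O at reflux give 5-(benzyloxy)-2-(hydroxymethyl)-4H-pyran-4-one F8.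
  - NaH and MeI in THF at 0 °C give 5-(benzyloxy)-2-(methoxymethyl)-4H-pyran-4-one F9.
  - Hydrogenolysis (H2, Pd/C, MeOH, 20 °C) frees the 5-OH to give 3.

## Further compounds

F1 | step 7 | 1-(2,4,6-trihydroxy-3-methoxyphenyl)ethanone | CC(=O)c1c(O)cc(O)c(OC)c1O
F2 | step 7 | 1-[4,6-bis(allyloxy)-2-hydroxy-3-methoxyphenyl]ethanone | CC(=O)c1c(O)c(OC)c(OCC=C)cc1OCC=C
F3 | step 7 | 4-(prenyloxy)benzaldehyde | CC(C)=CCOc1ccc(C=O)cc1
F4 | step 7 | (E)-1-[4,6-bis(allyloxy)-2-hydroxy-3-methoxyphenyl]-3-[4-(prenyloxy)phenyl]prop-2-en-1-one | COc1c(OCC=C)cc(OCC=C)c(C(=O)/C=C/c2ccc(OCC=C(C)C)cc2)c1O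
F5 | step 7 | 5,7-bis(allyloxy)-3-hydroxy-8-methoxy-2-[4-(prenyloxy)phenyl]-4H-chromen-4-one | COc1c(OCC=C)cc(OCC=C)c2c(=O)c(O)c(-c3ccc(OCC=C(C)C)cc3)oc12
F6 | step 7 | 5,7-bis(allyloxy)-8-methoxy-3-(prenyloxy)-2-[4-(prenyloxy)phenyl]-4H-chromen-4-one | COc1c(OCC=C)cc(OCC=C)c2c(=O)c(OCC=C(C)C)c(-c3ccc(OCC=C(C)C)cc3)oc12
F7 | step 6 | 3-hydroxy-2-(4-hydroxyphenyl)-6-(methoxymethyl)-4H-pyran-4-one | COCc1cc(=O)c(O)c(-c2ccc(O)cc2)o1
F8 | step 2 | 5-(benzyloxy)-2-(hydroxymethyl)-4H-pyran-4-one | O=c1cc(CO)occ1OCc1ccccc1
F9 | step 2 | 5-(benzyloxy)-2-(methoxymethyl)-4H-pyran-4-one | COCc1cc(=O)c(OCc2ccccc2)co1
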